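## Analysis of the target

The target is a 2-arylbenzofuran-3-carbaldehyde: C2 carries a 2,4-dihydroxyphenyl ring, C3 the formyl group, and the benzo ring A (C3a to C7a) carries a free hydroxyl at C4, a 2-hydroxy-3-methylbut-3-enyl chain at C5 and a methoxy group at C6, so that C7 is its only hydrogen. There is a single stereocentre, the carbinol carbon C2'' of the chain, with (R) configuration; it stands alone, two bonds from ring A, so nothing in the flat core can control it. The sensitive points are the aldehyde (flanked by the 4-hydroxyl and able to close to a lactol with the 2'-hydroxyl), two very electron-rich arenes, and a secondary allylic alcohol next to a 1,1-disubstituted alkene, which excludes hydrogenolysis and tolerates only mild acid. The difficulty is density of substitution: the furan is fully substituted, ring A is pentasubstituted, its three oxygens (O1, O4, O6) must end in three different states, and the carbon chain sits between two of them. Late formylation or alkylation of a preformed benzofuran would have to choose between C3, C5, C7 and the resorcinol ring. The route rests on reading ring A as a resorcinol: O4 and O6 are meta, with the carbon-substituted C5 between them, which is the enol form of a cyclohexane-1,3-dione and therefore the product of a ketone carbonyl (C4) and an ester carbonyl (C6) joined through the α-carbon of the ketone (C5). That α-carbon can carry the finished chiral chain, and the other ring A atoms (C3a, C7a, C7) come from a 3-acylfuran-2-ylacetate.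

## Retrosynthetic reasoning

**27 back to 24 (no skeletal change).** The O–CH2 bonds of the two aryl MOM ethers and the O–Si bond of the silyl ether are cut last (27 to 26), because the free resorcinol hydroxyls and the free allylic alcohol are the groups least able to survive earlier steps. The O6–CH3 bond is cut next (26 to 25). It is formed at the aldehyde stage because in 25 the 4-hydroxyl is hydrogen-bonded to the formyl oxygen and shielded by its two neighbours, which leaves O6 as the reactive phenol. The formyl group is then traced to its dimethyl acetal (25 to 24), since a free aldehyde would be a competing electrophile in the ring-forming step.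

**24 to 23 (C5–C6, the strategic cut).** Cutting C5–C6 leaves the ketone carbon (C4) on furan C3 and puts the ester carbon (C6) in a two-carbon arm on furan C2. The nucleophilic carbon is then the α-carbon of the ketone, which already bears the complete chain with its stereocentre. Cutting C4–C5 instead would put the ketone in the arm, where a doubly activated methylene would dominate the enolate chemistry. Cutting inside the furan would give up a heterocycle whose substitution pattern can be fixed position by position. The forward reaction has to form one C–C bond intramolecularly and aromatise; no stereocentre is created and none lies within reach of the base.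

**23 to 22 (C7–C7a, the acetate arm).** The bond between the arm CH2 and furan C2 is cut so that the acidic arylacetate unit is absent while organolithium chemistry builds the ketone. In 22 this carbon carries chlorine, which is inert to halogen–lithium exchange and, next to the ketone, is a vinylogous acid chloride. The forward step joins it to a zinc ester enolate under near-neutral conditions.

**22 to 13 and 20 (C3a–C4, the acyl bond).** This is the convergent cut: a 3-furyl nucleophile generated from the C–Br bond of 13 and an N-methoxy-N-methylamide 20 that holds the whole chain. A β-position of the furan cannot be reached by deprotonation, so it has to be marked by bromine from the start. The stereocentre is three atoms from the reacting carbonyl and is not affected.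

**20 to 14 (the chain).** Amide 20 is traced through hydroxy amide 19 to lactone 18 (O–Si bond, then amide C–N bond with ring opening). The isopropenyl C=CH2 bond is cut to ketone 17, and its C–CH3 bond to acid 15 through acid chloride 16. Acid 15 comes from D-glutamic acid 14 by replacing C–N with C–O with retention. The absolute configuration is thus taken from the chiral pool and no enantioselective step is needed.

**13 to 5 and 1 (the furan core and the aryl group).** The aryl–furan bond is cut to chlorobromofuran 10 and aryl iodide 4 (from 2 and 1). 10 is traced through acetal 8 and aldehyde 7 to the symmetrical 3,4-dibromofuran 5. 5 supplies both β-carbons already functionalised; one exchange desymmetrises it (formyl carbon on one side, bromine kept on the other). The bromine then distinguishes the two α-hydrogens: the one next to it is the more acidic and is replaced by chlorine first, and the remaining one, next to the acetal, receives the aryl group.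

## Alternatives that were turned down

**Alternative 1:** The disconnection is O1–C7a: the furan is closed last onto ring A, with the C3 carbon and the 2'-oxygen tied together as a lactone. The key step would be a CuI-catalysed intramolecular O-arylation (chelating nitrogen ligand, Cs2CO3) of the enol of the bromoaryl hydroxycoumarin A2, giving the coumestan A1, whose allyl ether marks the future O4.
- For it: closing a five-membered ring from an enolate oxygen onto an ortho C–Br bond is dependable Ullmann-type chemistry. The lactone protects the formyl carbon and O2' in one ring. The core comes convergently from a coumarin and a bromoarene with no regiochemical question on the furan. On these points it is stronger than the chosen route, which needs four steps of halogen-guided furan substitution.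
- Against it: after A1 the whole C5 chain and the only stereocentre are still missing. The allyl group has to be moved from O4 to C5 by aromatic Claisen rearrangement, cut down and rebuilt with a catalyst-controlled isopropenyl addition, all beside an aryl lactone that is sensitive to such nucleophiles. The lactone must then be half-reduced to the aldehyde level without over-reduction. A2 itself needs C-arylation of a 4-hydroxycoumarin by a 2,6-disubstituted arene cut from an unsymmetrically protected phloroglucinol.
- Comparison: the chosen strategy does its difficult work before ring A exists, brings the stereocentre in from D-glutamic acid, and delivers O4 and O6 as a distinguishable pair with the formyl carbon already at the right oxidation level.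

**Alternative 2:** The disconnection is at the carbinol C–O bond: the stereocentre is made from a C5 prenyl group. The key step would be Shi epoxidation of the prenyl benzofuran A4 (chiral dioxirane from the fructose-derived ketone and KHSO5) to the (R)-epoxide A3. Base-induced isomerisation of the epoxide to the allylic alcohol, adjustment of the C3 ester to the aldehyde and deprotection would follow.
- For it: prenyl is the cheapest precursor of the chain, one catalytic step sets the configuration, either enantiomer is available, and the sequence mirrors the likely biogenesis. For the side chain alone it is clearly more step-economic than the five steps spent on 20.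
- Against it: enantiomeric purity depends on the catalyst, for an alkene whose allylic carbon sits between two ortho oxygens. The oxidant meets two very electron-rich arenes. The epoxide lies next to ortho ether oxygens that open it to cyclic ethers under any acid. The isomerisation to the allylic alcohol needs strong amide bases beside a methyl ester, or a two-step selenium sequence. The ester needs a reduction–oxidation pair at the end. Most important, A4, a fully substituted benzofuran with three differentiated oxygens, must be made first, which is the problem the Claisen aromatisation solves.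
- Comparison: in place of the short chain synthesis, the chosen route offers certainty of configuration and no oxidation chemistry on the electron-rich core.

**Alternative 3:** The disconnection is the C3–formyl carbon bond: that carbon enters as CO. The key step would be a Pd(OAc)2-catalysed carbonylation (Cu(OAc)2 as oxidant) of the 2-(2-hydroxyaryl)benzofuran A6. The phenoxide guides divalent palladium to C3–H, CO inserts and the lactone of coumestan A5 closes.
- For it: A6 is available in very few steps by standard 2-arylbenzofuran chemistry. C3 is the innately nucleophilic position and the phenoxide reaches it through a six-membered palladacycle. The C1 unit is CO itself. In brevity to the carbonylated core this is the strongest of the four approaches, and it avoids a fully substituted furan.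
- Against it: the conditions are oxidising and hot on a phloroglucinol-type ring, and the chain problem is untouched. If the chain is installed before carbonylation, its alkene and allylic oxygen face divalent palladium, CO and a copper oxidant (Wacker-type oxidation, allylic ionisation, alkoxycarbonylation). If it is installed after, the natural method, metalation of C5 between O4 and O6 and opening of a chiral epoxide, is incompatible with the lactone. The lactone again needs half-reduction.
- Comparison: the chosen route is longer to the core, but it places every substituent by construction and carries the stereocentre from the start.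

Key step: step 14

Assumption: the target is treated as the open hydroxy aldehyde as drawn; its ring–chain tautomer (lactol with the 2'-hydroxyl) is regarded as freely equilibrating and not as a separate compound.

## Route

Step 1
Reactants: 1 4-bromoresorcinol
Product: 2 1-bromo-2,4-bis(methoxymethoxy)benzene
Conditions: MOMCl, i-Pr2NEt, CH2Cl2, 0 °C → rt
Reagents that add atoms: chloromethyl methyl ether, COCCl
Why: O-alkylation of both phenols by the reactive α-chloro ether; the MOM ethers tolerate every basic and organometallic step ahead and are removed by dilute acid at the end.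

Step 2
Reactants: 2 1-bromo-2,4-bis(methoxymethoxy)benzene
Product: 4 1-iodo-2,4-bis(methoxymethoxy)benzene, via aryllithium 3 (not isolated)
Conditions: n-BuLi, THF, −78 °C; I2, −78 °C → rt
Reagents that add atoms: iodine, II
Why: Bromine–lithium exchange at −78 °C is much faster than ortho-deprotonation, and the aryllithium is iodinated by I2; the iodide lets the later cross-coupling run in the presence of the C–Br and C–Cl bonds of the furan.

Step 3
Reactants: 5 3,4-dibromofuran
Product: 7 4-bromofuran-3-carbaldehyde, via 3-bromo-4-lithiofuran 6 (not isolated)
Conditions: n-BuLi (1.0 equiv), Et2O, −78 °C; DMF, −78 → 0 °C; H2O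
Reagents that add atoms: N,N-dimethylformamide, CN(C)C=O
Why: Single bromine–lithium exchange of the symmetrical dibromide and formylation with DMF; at −78 °C the 3-lithiofuran neither ring-opens nor migrates to an α-position.

Step 4
Reactants: 7 4-bromofuran-3-carbaldehyde
Product: 8 3-bromo-4-(dimethoxymethyl)furan
Conditions: HC(OMe)3, MeOH, p-TsOH·H2O (cat.), rt; NaHCO3
Reagents that add atoms: trimethyl orthoformate, COC(OC)OC; methanol, CO
Why: Acid-catalysed acetalisation driven by the orthoformate; the dimethyl acetal shields the formyl carbon from the bases, organolithiums and enolates of the following steps and is removed later by very mild acid.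

Step 5
Reactants: 8 3-bromo-4-(dimethoxymethyl)furan
Product: 10 3-bromo-2-chloro-4-(dimethoxymethyl)furan, via 2-lithiofuran 9 (not isolated)
Conditions: LiN(i-Pr)2, THF, −78 °C; C2Cl6, −78 °C → rt
Reagents that add atoms: hexachloroethane, ClC(Cl)(Cl)C(Cl)(Cl)Cl
Why: Lithium amides remove the α-hydrogen of 3-bromofurans that lies between the ring oxygen and the brominated carbon (inductive acidification), and the lithio species is chlorinated by hexachloroethane; chlorine survives the later bromine–lithium exchange and becomes reactive once the neighbouring ketone is in place.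

Step 6
Reactants: 10 3-bromo-2-chloro-4-(dimethoxymethyl)furan; 4 1-iodo-2,4-bis(methoxymethoxy)benzene
Product: 13 2-[2,4-bis(methoxymethoxy)phenyl]-4-bromo-5-chloro-3-(dimethoxymethyl)furan, via furyllithium 11 (not isolated), via furylzinc chloride 12 (not isolated)
Conditions: LiN(i-Pr)2, THF, −78 °C; ZnCl2, −78 °C → rt; 4, Pd(PPh3)4 (5 mol %), THF, 50 °C
Reagents that add atoms: none
Why: The only remaining ring hydrogen, an α-hydrogen next to the acetal, is removed by the amide base and the lithium is exchanged for zinc; Negishi coupling follows, in which zerovalent palladium inserts into the aryl C–I bond of 4 far faster than into the hindered furyl C–Br or the C–Cl bond.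

Step 7
Reactants: 14 D-glutamic acid
Product: 15 (R)-5-oxotetrahydrofuran-2-carboxylic acid
Conditions: NaNO2, aq. HCl, 0 °C → rt
Reagents that add atoms: none
Why: Diazotisation of the α-amino acid; the α-carboxylate displaces N2 to an α-lactone, which the side-chain carboxyl opens, so two inversions give the γ-lactone with net retention and the (R) centre of the target is taken from the chiral pool.

Step 8
Reactants: 15 (R)-5-oxotetrahydrofuran-2-carboxylic acid
Product: 17 (R)-5-acetyldihydrofuran-2(3H)-one, via acid chloride 16 (not isolated)
Conditions: (COCl)2, DMF (cat.), CH2Cl2, 0 °C → rt; MeMgBr, Fe(acac)3 (3 mol %), THF, −78 °C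
Reagents that add atoms: methylmagnesium bromide, C[Mg]Br; oxalyl chloride, O=C(Cl)C(=O)Cl (chlorine of 16 only)
Why: Acid chloride formation and iron-catalysed acyl cross-coupling with the methyl Grignard reagent, a ketone synthesis that at −78 °C is much faster than addition to the lactone or to the product ketone; the cold, short contact and acidic quench limit enolisation of the α-acyloxy ketone.

Step 9
Reactants: 17 (R)-5-acetyldihydrofuran-2(3H)-one
Product: 18 (R)-5-(prop-1-en-2-yl)dihydrofuran-2(3H)-one
Conditions: Zn, CH2Br2, TiCl4, THF, 0 °C → rt
Reagents that add atoms: dibromomethane, BrCBr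
Why: Takai–Lombardo methylenation converts the ketone into the 1,1-disubstituted alkene without touching the lactone and, being non-basic, without enolising the stereocentre α to the ketone.

Step 10
Reactants: 18 (R)-5-(prop-1-en-2-yl)dihydrofuran-2(3H)-one
Product: 19 (4R)-4-hydroxy-N-methoxy-N,5-dimethylhex-5-enamide
Conditions: MeNH(OMe)·HCl, AlMe3, CH2Cl2, 0 °C → rt
Reagents that add atoms: N,O-dimethylhydroxylamine hydrochloride, CNOC.Cl
Why: Aluminium amide aminolysis of the lactone (Weinreb amide formation) breaks the acyl C–O bond, so the carbinol stereocentre is not involved.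

Step 11
Reactants: 19 (4R)-4-hydroxy-N-methoxy-N,5-dimethylhex-5-enamide
Product: 20 (4R)-4-(tert-butyldimethylsilyloxy)-N-methoxy-N,5-dimethylhex-5-enamide
Conditions: TBSCl, imidazole, DMF, rt
Reagents that add atoms: tert-butyldimethylsilyl chloride, CC(C)(C)[Si](C)(C)Cl
Why: Standard silylation of the secondary allylic alcohol; it stops relactonisation of the γ-hydroxy amide and later keeps an alkoxide from adding to the ketone during the Claisen step.

Step 12
Reactants: 13 2-[2,4-bis(methoxymethoxy)phenyl]-4-bromo-5-chloro-3-(dimethoxymethyl)furan; 20 (4R)-4-(tert-butyldimethylsilyloxy)-N-methoxy-N,5-dimethylhex-5-enamide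
Product: 22 (4R)-1-[5-[2,4-bis(methoxymethoxy)phenyl]-2-chloro-4-(dimethoxymethyl)furan-3-yl]-4-(tert-butyldimethylsilyloxy)-5-methylhex-5-en-1-one, via 3-furyllithium 21 (not isolated)
Conditions: n-BuLi (1.05 equiv), THF, −78 °C; 20, −78 → −40 °C; AcOH (1.1 equiv), −78 °C, then H2O
Reagents that add atoms: none
Why: Bromine–lithium exchange takes place at C–Br and not at C–Cl, and the 3-furyllithium is acylated only once by the Weinreb amide because the chelated tetrahedral adduct persists until the quench; holding the mixture at or below −40 °C avoids ring-opening of the 3-lithiofuran.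

Step 13
Reactants: 22 (4R)-1-[5-[2,4-bis(methoxymethoxy)phenyl]-2-chloro-4-(dimethoxymethyl)furan-3-yl]-4-(tert-butyldimethylsilyloxy)-5-methylhex-5-en-1-one
Product: 23 methyl 2-[5-[2,4-bis(methoxymethoxy)phenyl]-4-(dimethoxymethyl)-3-[(4R)-4-(tert-butyldimethylsilyloxy)-5-methylhex-5-enoyl]furan-2-yl]acetate
Conditions: BrZnCH2CO2Me (2.2 equiv; from BrCH2CO2Me, Zn, THF), Pd2(dba)3 (2.5 mol %), 2-dicyclohexylphosphino-2',4',6'-triisopropylbiphenyl (10 mol %), THF, 45 °C
Reagents that add atoms: bromo(2-methoxy-2-oxoethyl)zinc, COC(=O)C[Zn]Br (prepared from methyl bromoacetate, COC(=O)CBr)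
Why: Palladium-catalysed α-arylation of a zinc ester enolate (Reformatsky reagent) with a heteroaryl chloride; the C–Cl bond is activated as a vinylogous acid chloride by the adjacent ketone and the ring oxygen, and the nearly neutral zinc enolate tolerates the enolisable ketone, the acetal and the MOM and silyl ethers.

Step 14
Reactants: 23 methyl 2-[5-[2,4-bis(methoxymethoxy)phenyl]-4-(dimethoxymethyl)-3-[(4R)-4-(tert-butyldimethylsilyloxy)-5-methylhex-5-enoyl]furan-2-yl]acetate
Product: 24 2-[2,4-bis(methoxymethoxy)phenyl]-5-[(2R)-2-(tert-butyldimethylsilyloxy)-3-methylbut-3-enyl]-3-(dimethoxymethyl)benzofuran-4,6-diol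
Conditions: KOtBu (3 equiv), THF (0.02 M), 0 °C → rt; AcOH (3 equiv), 0 °C; crude product taken on directly
Reagents that add atoms: none
Why: tert-Butoxide deprotonates reversibly both the furylacetate CH2 and the CH2 α to the ketone; the ester enolate could only close a four-membered ring onto the ketone and returns to the equilibrium, whereas the ketone enolate carbon (future C5, carrying the chain) lies six atoms from the ester carbonyl (future C6) and adds to it. Loss of methoxide gives the cyclic 1,3-diketone, which tautomerises to the aromatic 4,6-dihydroxybenzofuran and is deprotonated twice, so the sequence is irreversible. The closest known reaction is the base-induced Claisen (Dieckmann-type) cyclisation of 2-acylarylacetic esters to arene-1,3-diols. Ring A closes in a 6-(enolendo)-exo-trig mode, which is favoured for enolates. O-acylation to the enol lactone is reversible under alkoxide and drains into the C-acylated aromatic product. No stereocentre is formed, and the existing one is γ to the ketone, so neither enolisation nor β-elimination of the silyloxy group can reach it. The step needs intramolecular C-acylation to win over intermolecular condensation; dilution and the absence of any other electrophile (the formyl carbon is an acetal) should secure this.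

Step 15
Reactants: 24 2-[2,4-bis(methoxymethoxy)phenyl]-5-[(2R)-2-(tert-butyldimethylsilyloxy)-3-methylbut-3-enyl]-3-(dimethoxymethyl)benzofuran-4,6-diol
Product: 25 2-[2,4-bis(methoxymethoxy)phenyl]-5-[(2R)-2-(tert-butyldimethylsilyloxy)-3-methylbut-3-enyl]-4,6-dihydroxybenzofuran-3-carbaldehyde
Conditions: pyridinium p-toluenesulfonate (cat.), acetone/H2O (10:1), rt
Reagents that add atoms: water, O
Why: Acetal hydrolysis; the acetal of a 3-formylbenzofuran ionises easily because O1 stabilises the oxocarbenium ion through C2=C3, so a weak acid should suffice and leave the aryl MOM ethers and the silyl ether in place.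

Step 16
Reactants: 25 2-[2,4-bis(methoxymethoxy)phenyl]-5-[(2R)-2-(tert-butyldimethylsilyloxy)-3-methylbut-3-enyl]-4,6-dihydroxybenzofuran-3-carbaldehyde
Product: 26 2-[2,4-bis(methoxymethoxy)phenyl]-5-[(2R)-2-(tert-butyldimethylsilyloxy)-3-methylbut-3-enyl]-4-hydroxy-6-methoxybenzofuran-3-carbaldehyde
Conditions: MeI (1.1 equiv), K2CO3 (1.1 equiv), acetone, rt
Reagents that add atoms: iodomethane, CI
Why: Williamson O-methylation with one equivalent of reagent; the 4-hydroxyl is hydrogen-bonded to the formyl oxygen and squeezed between C3 and the C5 chain, so the freer and more acidic 6-hydroxyl should react first.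

Step 17
Reactants: 26 2-[2,4-bis(methoxymethoxy)phenyl]-5-[(2R)-2-(tert-butyldimethylsilyloxy)-3-methylbut-3-enyl]-4-hydroxy-6-methoxybenzofuran-3-carbaldehyde
Product: 27 2-(2,4-dihydroxyphenyl)-4-hydroxy-5-[(2R)-2-hydroxy-3-methylbut-3-enyl]-6-methoxybenzofuran-3-carbaldehyde
Conditions: 2 M aq. HCl/THF (1:3), 40 °C
Reagents that add atoms: none
Why: Acid hydrolysis of the two aryl MOM acetals and of the secondary silyl ether in one operation; water and not an alcohol is the co-solvent so that the aldehyde and the 2'-hydroxyl are not trapped as a mixed cyclic acetal, and dilute acid at low temperature spares the allylic alcohol.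

## Compound list

1 | 4-bromoresorcinol (4-bromobenzene-1,3-diol) | Oc1ccc(Br)c(O)c1 | starting material
2 | 1-bromo-2,4-bis(methoxymethoxy)benzene | COCOc1ccc(Br)c(OCOC)c1 | intermediate
3 | [2,4-bis(methoxymethoxy)phenyl]lithium | [Li]c1ccc(OCOC)cc1OCOC | intermediate
4 | 1-iodo-2,4-bis(methoxymethoxy)benzene | COCOc1ccc(I)c(OCOC)c1 | intermediate
5 | 3,4-dibromofuran | Brc1cocc1Br | starting material
6 | (4-bromofuran-3-yl)lithium | [Li]c1cocc1Br | intermediate
7 | 4-bromofuran-3-carbaldehyde | O=Cc1cocc1Br | intermediate
8 | 3-bromo-4-(dimethoxymethyl)furan | COC(OC)c1cocc1Br | intermediate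
9 | [3-bromo-4-(dimethoxymethyl)furan-2-yl]lithium | COC(OC)c1coc([Li])c1Br | intermediate
10 | 3-bromo-2-chloro-4-(dimethoxymethyl)furan | COC(OC)c1coc(Cl)c1Br | intermediate
11 | [4-bromo-5-chloro-3-(dimethoxymethyl)furan-2-yl]lithium | COC(OC)c1c([Li])oc(Cl)c1Br | intermediate
12 | [4-bromo-5-chloro-3-(dimethoxymethyl)furan-2-yl]zinc chloride | COC(OC)c1c([Zn]Cl)oc(Cl)c1Br | intermediate
13 | 2-[2,4-bis(methoxymethoxy)phenyl]-4-bromo-5-chloro-3-(dimethoxymethyl)furan | COC(OC)c1c(Br)c(Cl)oc1-c1ccc(OCOC)cc1OCOC | intermediate
14 | D-glutamic acid ((R)-2-aminopentanedioic acid) | N[C@H](CCC(=O)O)C(=O)O | starting material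
15 | (R)-5-oxotetrahydrofuran-2-carboxylic acid | OC(=O)[C@H]1CCC(=O)O1 | intermediate
16 | (R)-5-oxotetrahydrofuran-2-carbonyl chloride | O=C(Cl)[C@H]1CCC(=O)O1 | intermediate
17 | (R)-5-acetyldihydrofuran-2(3H)-one | CC(=O)[C@H]1CCC(=O)O1 | intermediate
18 | (R)-5-(prop-1-en-2-yl)dihydrofuran-2(3H)-one | C=C(C)[C@H]1CCC(=O)O1 | intermediate
19 | (4R)-4-hydroxy-N-methoxy-N,5-dimethylhex-5-enamide | C=C(C)[C@H](O)CCC(=O)N(C)OC | intermediate
20 | (4R)-4-(tert-butyldimethylsilyloxy)-N-methoxy-N,5-dimethylhex-5-enamide | C=C(C)[C@H](O[Si](C)(C)C(C)(C)C)CCC(=O)N(C)OC | intermediate
21 | [5-[2,4-bis(methoxymethoxy)phenyl]-2-chloro-4-(dimethoxymethyl)furan-3-yl]lithium | COC(OC)c1c([Li])c(Cl)oc1-c1ccc(OCOC)cc1OCOC | intermediate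
22 | (4R)-1-[5-[2,4-bis(methoxymethoxy)phenyl]-2-chloro-4-(dimethoxymethyl)furan-3-yl]-4-(tert-butyldimethylsilyloxy)-5-methylhex-5-en-1-one | C=C(C)[C@H](O[Si](C)(C)C(C)(C)C)CCC(=O)c1c(Cl)oc(-c2ccc(OCOC)cc2OCOC)c1C(OC)OC | intermediate
23 | methyl 2-[5-[2,4-bis(methoxymethoxy)phenyl]-4-(dimethoxymethyl)-3-[(4R)-4-(tert-butyldimethylsilyloxy)-5-methylhex-5-enoyl]furan-2-yl]acetate | C=C(C)[C@H](O[Si](C)(C)C(C)(C)C)CCC(=O)c1c(CC(=O)OC)oc(-c2ccc(OCOC)cc2OCOC)c1C(OC)OC | intermediate
24 | 2-[2,4-bis(methoxymethoxy)phenyl]-5-[(2R)-2-(tert-butyldimethylsilyloxy)-3-methylbut-3-enyl]-3-(dimethoxymethyl)benzofuran-4,6-diol | C=C(C)[C@H](O[Si](C)(C)C(C)(C)C)Cc1c(O)cc2oc(-c3ccc(OCOC)cc3OCOC)c(C(OC)OC)c2c1O | intermediate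
25 | 2-[2,4-bis(methoxymethoxy)phenyl]-5-[(2R)-2-(tert-butyldimethylsilyloxy)-3-methylbut-3-enyl]-4,6-dihydroxybenzofuran-3-carbaldehyde | C=C(C)[C@H](O[Si](C)(C)C(C)(C)C)Cc1c(O)cc2oc(-c3ccc(OCOC)cc3OCOC)c(C=O)c2c1O | intermediate
26 | 2-[2,4-bis(methoxymethoxy)phenyl]-5-[(2R)-2-(tert-butyldimethylsilyloxy)-3-methylbut-3-enyl]-4-hydroxy-6-methoxybenzofuran-3-carbaldehyde | C=C(C)[C@H](O[Si](C)(C)C(C)(C)C)Cc1c(OC)cc2oc(-c3ccc(OCOC)cc3OCOC)c(C=O)c2c1O | intermediate
27 | 2-(2,4-dihydroxyphenyl)-4-hydroxy-5-[(2R)-2-hydroxy-3-methylbut-3-enyl]-6-methoxybenzofuran-3-carbaldehyde | C=C(C)[C@H](O)Cc1c(OC)cc2oc(-c3ccc(O)cc3O)c(C=O)c2c1O | target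

## Step count and least certain steps

Total step count: 17. Longest linear sequence: 11 steps (steps 7 to 17, from 14 to 27); the furan branch (steps 3 to 6) and the aryl branch (steps 1 and 2) join it at steps 12 and 6.

**Step 14 (key step).** The substrate may rest as the enolate of the furylacetate, its most acidic site, while the ketone, twisted between two ortho substituents, enolises slowly; intermolecular ester condensation can then compete with ring closure. Fallback, starting from 23: the methyl ester is saponified (LiOH, THF/H2O, then cold dilute HCl to pH 4) to the keto acid F1. Ac2O in pyridine dehydrates this to the enol lactone F2, in which the carboxyl has acylated the enol oxygen of the ketone. NaOMe in MeOH/THF should open F2 at the lactone carbonyl, which releases the ketone enolate and a neutral methyl ester in the same molecule at the same moment; these close as in the main route and the sequence returns at 24.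

**Step 13.** The zinc enolate may add to the ketone carbonyl (Reformatsky addition), or the C–Cl bond may be reduced, because zinc enolates are carbonyl nucleophiles and the palladium centre is crowded after oxidative addition. Fallback, starting from 22: the vinylogous acid chloride is used without a metal at the bond-forming stage. The sodium salt of allyl methyl malonate (NaH, THF) should displace chloride by addition–elimination and give the furyl malonate F3. Pd(PPh3)4 and morpholine then remove the allyl ester, the malonic half acid loses CO2, and the route is rejoined at 23.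

**Step 16.** Site selectivity may be lost (methylation at O4 or at both oxygens, or C-methylation at C7), because the hydrogen bond to the formyl group closes a seven-membered ring and may bias less strongly than a salicylaldehyde-type chelate. Fallback, starting from 24: methylation is done before the aldehyde is unmasked. In the acetal the 4-hydroxyl is buried between the C5 chain and the dimethoxymethyl group, so MeI/K2CO3 should give the 6-methyl ether acetal F4 on steric grounds; hydrolysis of the acetal (pyridinium p-toluenesulfonate, wet acetone) returns to 26.

**Step 17.** The allylic alcohol may ionise or hydrate, or the chain may cyclise onto the 4-hydroxyl, before the second MOM ether is cleaved, because acid that hydrolyses aryl MOM ethers can also protonate a 1,1-disubstituted alkene. Fallback, starting from 26: deprotection in two stages without Brønsted acid. Bu4NF in THF removes the silyl group and gives the bis-MOM carbinol F5. Me3SiOTf with 2,2'-bipyridyl (CH2Cl2, 0 °C, then water) exchanges the aryl MOM groups for trimethylsilyl ethers that are hydrolysed on aqueous work-up, arriving at 27.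

**Step 5.** Regiocontrol of the deprotonation may be lost (removal of the α-hydrogen next to the acetal instead of the one next to bromine), because the acetal can guide the lithium amide by coordination. Fallback, starting from 8: if the acetal side is metalated preferentially, the order of the two α-functionalisations is inverted. LiN(i-Pr)2 gives the furyllithium F6, ZnCl2 the furylzinc chloride F7, and coupling with 4 under Pd(PPh3)4 the aryl bromofuran F8. Its only remaining ring hydrogen, now necessarily the one next to bromine, is removed by LiN(i-Pr)2 to give the furyllithium F9, and C2Cl6 delivers 13.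

## Further compounds

F1 | step 14 | 2-[5-[2,4-bis(methoxymethoxy)phenyl]-4-(dimethoxymethyl)-3-[(4R)-4-(tert-butyldimethylsilyloxy)-5-methylhex-5-enoyl]furan-2-yl]acetic acid | C=C(C)[C@H](O[Si](C)(C)C(C)(C)C)CCC(=O)c1c(CC(=O)O)oc(-c2ccc(OCOC)cc2OCOC)c1C(OC)OC
F2 | step 14 | 2-[2,4-bis(methoxymethoxy)phenyl]-4-[(3R)-3-(tert-butyldimethylsilyloxy)-4-methylpent-4-enylidene]-3-(dimethoxymethyl)-4,7-dihydro-6H-furo[3,2-c]pyran-6-one (enol lactone) | C=C(C)[C@H](O[Si](C)(C)C(C)(C)C)CC=C1OC(=O)Cc2oc(-c3ccc(OCOC)cc3OCOC)c(C(OC)OC)c21
F3 | step 13 | allyl methyl 2-[5-[2,4-bis(methoxymethoxy)phenyl]-4-(dimethoxymethyl)-3-[(4R)-4-(tert-butyldimethylsilyloxy)-5-methylhex-5-enoyl]furan-2-yl]malonate | C=C(C)[C@H](O[Si](C)(C)C(C)(C)C)CCC(=O)c1c(C(C(=O)OC)C(=O)OCC=C)oc(-c2ccc(OCOC)cc2OCOC)c1C(OC)OC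
F4 | step 16 | 2-[2,4-bis(methoxymethoxy)phenyl]-5-[(2R)-2-(tert-butyldimethylsilyloxy)-3-methylbut-3-enyl]-3-(dimethoxymethyl)-6-methoxybenzofuran-4-ol | C=C(C)[C@H](O[Si](C)(C)C(C)(C)C)Cc1c(OC)cc2oc(-c3ccc(OCOC)cc3OCOC)c(C(OC)OC)c2c1O
F5 | step 17 | 2-[2,4-bis(methoxymethoxy)phenyl]-4-hydroxy-5-[(2R)-2-hydroxy-3-methylbut-3-enyl]-6-methoxybenzofuran-3-carbaldehyde | C=C(C)[C@H](O)Cc1c(OC)cc2oc(-c3ccc(OCOC)cc3OCOC)c(C=O)c2c1O
F6 | step 5 | [4-bromo-3-(dimethoxymethyl)furan-2-yl]lithium | COC(OC)c1c(Br)coc1[Li]
F7 | step 5 | [4-bromo-3-(dimethoxymethyl)furan-2-yl]zinc chloride | COC(OC)c1c(Br)coc1[Zn]Cl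
F8 | step 5 | 2-[2,4-bis(methoxymethoxy)phenyl]-4-bromo-3-(dimethoxymethyl)furan | COC(OC)c1c(Br)coc1-c1ccc(OCOC)cc1OCOC
F9 | step 5 | [5-[2,4-bis(methoxymethoxy)phenyl]-3-bromo-4-(dimethoxymethyl)furan-2-yl]lithium | COC(OC)c1c(Br)c([Li])oc1-c1ccc(OCOC)cc1OCOC
A1 | alternative 1 | coumestan with allyl ether on the future 4-oxygen, 6-methoxy group and MOM ether on the resorcinol ring | C=CCOc1cc(OC)cc2oc3c(c12)C(=O)Oc1cc(OCOC)ccc1-3
A2 | alternative 1 | 3-(2-allyloxy-6-bromo-4-methoxyphenyl)-4-hydroxy-7-(methoxymethoxy)coumarin | C=CCOc1cc(OC)cc(Br)c1C1=C(O)c2ccc(OCOC)cc2OC1=O
A3 | alternative 2 | methyl 2-[2,4-bis(methoxymethoxy)phenyl]-5-[[(2R)-3,3-dimethyloxiran-2-yl]methyl]-6-methoxy-4-(methoxymethoxy)benzofuran-3-carboxylate | CC1(C)[C@H](O1)Cc1c(OC)cc2oc(-c3ccc(OCOC)cc3OCOC)c(C(=O)OC)c2c1OCOC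
A4 | alternative 2 | methyl 2-[2,4-bis(methoxymethoxy)phenyl]-6-methoxy-4-(methoxymethoxy)-5-(3-methylbut-2-enyl)benzofuran-3-carboxylate | CC(C)=CCc1c(OC)cc2oc(-c3ccc(OCOC)cc3OCOC)c(C(=O)OC)c2c1OCOC
A5 | alternative 3 | coumestan with 6-methoxy group, 4-MOM ether and triisopropylsilyl ether on the resorcinol ring | COc1cc(OCOC)c2c(c1)oc1c2C(=O)Oc2cc(O[Si](C(C)C)(C(C)C)C(C)C)ccc2-1
A6 | alternative 3 | 2-[6-methoxy-4-(methoxymethoxy)benzofuran-2-yl]-5-(triisopropylsilyloxy)phenol | COc1cc(OCOC)c2cc(-c3ccc(O[Si](C(C)C)(C(C)C)C(C)C)cc3O)oc2c1
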